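**Retrosynthetic overview**
- Target ⇐ Pd(0) removal of two O-allyl groups ⇐ 2',4'-di-O-allyl isoflav-3-ene ⇐ hydride reduction and dehydration of the isoflavone (as isoflavone reductase → isoflavanol → dehydration).
- Isoflavone ⇐ flavanone by oxidative C2→C3 aryl migration with iodine(III) on the enol silane (isoflavone-synthase mimic).
- Flavanone ⇐ 2'-hydroxychalcone by 6-endo oxa-Michael closure (chalcone-isomerase mimic) ⇐ Claisen–Schmidt condensation of the A-ring acetophenone with 2,4-bis(allyloxy)benzaldehyde.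
- Acetophenone ⇐ symmetric 3,5-dimethoxy-4-prenylphenol (its two ortho positions are equivalent, so the 6-prenyl pattern is fixed) ⇐ 3,5-dimethoxyphenol by silyl-controlled C4 lithiation and prenylation.
- Ring order: A and B rings are bought; the pyran ring is closed once (oxa-Michael), then rearranged, reduced and dehydrated.

Assumption: the target has no stereocentre and its only ring alkene is endocyclic, so it is achiral; racemic or diastereomeric intermediates are acceptable because their stereocentres are destroyed before the end.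

**Step 1**
Reactants: 1 3,5-dimethoxyphenol
Product: 2 (3,5-dimethoxyphenoxy)triisopropylsilane
Conditions: TIPSCl, imidazole, DMF, rt
Reagents that add atoms: triisopropylsilyl chloride, CC(C)[Si](Cl)(C(C)C)C(C)C
Why: Imidazole-promoted O-silylation of a phenol; the bulky, weakly coordinating OTIPS group shields C2/C6 and leaves the two OMe groups to direct the lithiation in step 2.

**Step 2**
Reactants: 2 (3,5-dimethoxyphenoxy)triisopropylsilane
Product: 5 3,5-dimethoxy-4-(3-methylbut-2-en-1-yl)phenol, via aryllithium 3 (not isolated), via prenylated TIPS ether 4 (not isolated)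
Conditions: n-BuLi, TMEDA, THF, 0 °C→rt; CuBr·SMe2 (10 mol %), prenyl bromide, −78→0 °C; then TBAF, rt; aq NH4Cl
Reagents that add atoms: prenyl bromide (1-bromo-3-methylbut-2-ene), CC(C)=CCBr
Why: Directed ortho-metalation takes place at C4 between the two cooperating OMe groups, copper-catalysed SN2 allylation gives the linear prenyl group, and fluoride desilylation in the same flask frees the symmetric phenol.

**Step 3**
Reactants: 5 3,5-dimethoxy-4-(3-methylbut-2-en-1-yl)phenol
Product: 7 1-[6-hydroxy-2,4-dimethoxy-3-(3-methylbut-2-en-1-yl)phenyl]ethan-1-one, via difluoroboron chelate 6 (not isolated)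
Conditions: Ac2O, BF3·OEt2, CH2Cl2, 0 °C→rt; then aq NaOAc/MeOH, 50 °C
Reagents that add atoms: acetic anhydride, CC(=O)OC(C)=O
Why: BF3-mediated Friedel–Crafts/Fries-type ortho-acetylation of a phloroglucinol-type phenol, driven by the BF2 chelate, gives a single regioisomer because both free ring positions are equivalent, and the prenyl group has no neighbouring OH to cyclise onto.

**Step 4**
Reactants: 8 2,4-dihydroxybenzaldehyde
Product: 9 2,4-bis(allyloxy)benzaldehyde
Conditions: allyl bromide, K2CO3, DMF, 60 °C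
Reagents that add atoms: allyl bromide, C=CCBr
Why: Williamson etherification installs base-, acid- and hydride-stable phenol protection that can later be removed with Pd(0) under non-acidic conditions.

**Step 5**
Reactants: 7 1-[6-hydroxy-2,4-dimethoxy-3-(3-methylbut-2-en-1-yl)phenyl]ethan-1-one; 9 2,4-bis(allyloxy)benzaldehyde
Product: 11 (±)-2-[2,4-bis(allyloxy)phenyl]-5,7-dimethoxy-6-prenylchroman-4-one, via chalcone 10 (not isolated)
Conditions: KOH (50 % aq), EtOH, rt, 48 h; then AcOH to pH 7–8 (KOAc buffer), reflux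
Reagents that add atoms: none
Why: Claisen–Schmidt condensation gives the (E)-2'-hydroxychalcone, which on buffering closes by 6-endo oxa-Michael addition (favoured by the 6'-OMe group) to the flavanone, whose C2 centre is racemic and is erased in step 6.

**Step 6**
Reactants: 11 (±)-2-[2,4-bis(allyloxy)phenyl]-5,7-dimethoxy-6-prenylchroman-4-one
Product: 13 3-[2,4-bis(allyloxy)phenyl]-5,7-dimethoxy-6-prenyl-4H-chromen-4-one, via TMS enol ether 12 (not isolated)
Conditions: TMSOTf, Et3N, CH2Cl2, 0 °C; pentane, filter, concentrate; then PhI(OH)OTs (Koser's reagent, 1.05 equiv), CH2Cl2/MeCN, −40→0 °C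
Reagents that add atoms: none
Why: Proposed new method: the preformed enol silane (Mayr N about 5–6, against about 1–2 for the prenyl and allyl alkenes) attacks iodine(III) at C3 anti to the C2 aryl group, the antiperiplanar electron-rich 2,4-dialkoxyphenyl then migrates C2→C3 as PhI leaves with O1 stabilising the C2 oxocarbenium, and loss of H3 gives the isoflavone; the closest known reactions are the Koser-reagent oxidative 2,3-aryl migration of flavanones to isoflavones and the α-functionalisation of silyl enol ethers with the same reagent.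

**Step 7**
Reactants: 13 3-[2,4-bis(allyloxy)phenyl]-5,7-dimethoxy-6-prenyl-4H-chromen-4-one
Product: 15 3-[2,4-bis(allyloxy)phenyl]-5,7-dimethoxy-6-prenyl-2H-chromene, via isoflavan-4-ol 14 (not isolated)
Conditions: NaBH4, THF/EtOH, 0 °C→rt; aq work-up; then Burgess reagent, THF, 50 °C
Reagents that add atoms: none
Why: Borohydride conjugate reduction followed by carbonyl reduction of the vinylogous ester gives the isoflavan-4-ol (cis/trans mixture), and Burgess dehydration of this highly stabilised benzylic alcohol (syn-elimination or ion-pair E1) can only give the C3=C4 alkene because H3 is the only β-hydrogen, while the 2'-O-allyl group prevents pterocarpan closure.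

**Step 8**
Reactants: 15 3-[2,4-bis(allyloxy)phenyl]-5,7-dimethoxy-6-prenyl-2H-chromene
Product: 16 dehydroglyasperin D
Conditions: Pd(PPh3)4 (5 mol %), morpholine, THF, rt, argon
Reagents that add atoms: none
Why: Tsuji–Trost-type deallylation, in which the terminal aryl allyl ethers ionise to π-allyl palladium that morpholine traps, frees both phenols without acid (which would close the 2'-OH onto C4 to a pterocarpan), and leaves the prenyl group and the hindered cyclic chromene C–O bond untouched.

**Compound list**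
1 | 3,5-dimethoxyphenol | COc1cc(O)cc(OC)c1 | starting material
2 | (3,5-dimethoxyphenoxy)triisopropylsilane | COc1cc(O[Si](C(C)C)(C(C)C)C(C)C)cc(OC)c1 | intermediate
3 | [2,6-dimethoxy-4-(triisopropylsilyloxy)phenyl]lithium | [Li]c1c(OC)cc(O[Si](C(C)C)(C(C)C)C(C)C)cc1OC | intermediate
4 | [3,5-dimethoxy-4-(3-methylbut-2-en-1-yl)phenoxy]triisopropylsilane | COc1cc(O[Si](C(C)C)(C(C)C)C(C)C)cc(OC)c1CC=C(C)C | intermediate
5 | 3,5-dimethoxy-4-(3-methylbut-2-en-1-yl)phenol | COc1cc(O)cc(OC)c1CC=C(C)C | intermediate
6 | difluoroboron chelate of acetophenone 7 (2,2-difluoro-5,7-dimethoxy-4-methyl-6-prenyl-1,3,2-benzodioxaborinine) | CC1=[O+][B-](F)(F)Oc2cc(OC)c(CC=C(C)C)c(OC)c21 | intermediate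
7 | 1-[6-hydroxy-2,4-dimethoxy-3-(3-methylbut-2-en-1-yl)phenyl]ethan-1-one | CC(=O)c1c(O)cc(OC)c(CC=C(C)C)c1OC | intermediate
8 | 2,4-dihydroxybenzaldehyde | O=Cc1ccc(O)cc1O | starting material
9 | 2,4-bis(allyloxy)benzaldehyde | O=Cc1ccc(OCC=C)cc1OCC=C | intermediate
10 | (E)-3-[2,4-bis(allyloxy)phenyl]-1-[6-hydroxy-2,4-dimethoxy-3-prenylphenyl]prop-2-en-1-one | COc1cc(O)c(C(=O)/C=C/c2ccc(OCC=C)cc2OCC=C)c(OC)c1CC=C(C)C | intermediate
11 | (±)-2-[2,4-bis(allyloxy)phenyl]-5,7-dimethoxy-6-prenylchroman-4-one | COc1cc2OC(c3ccc(OCC=C)cc3OCC=C)CC(=O)c2c(OC)c1CC=C(C)C | intermediate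
12 | (±)-{2-[2,4-bis(allyloxy)phenyl]-5,7-dimethoxy-6-prenyl-2H-chromen-4-yl}oxy(trimethyl)silane | COc1cc2OC(c3ccc(OCC=C)cc3OCC=C)C=C(O[Si](C)(C)C)c2c(OC)c1CC=C(C)C | intermediate
13 | 3-[2,4-bis(allyloxy)phenyl]-5,7-dimethoxy-6-prenyl-4H-chromen-4-one | COc1cc2occ(-c3ccc(OCC=C)cc3OCC=C)c(=O)c2c(OC)c1CC=C(C)C | intermediate
14 | 3-[2,4-bis(allyloxy)phenyl]-5,7-dimethoxy-6-prenylchroman-4-ol (cis/trans mixture, racemic) | COc1cc2OCC(c3ccc(OCC=C)cc3OCC=C)C(O)c2c(OC)c1CC=C(C)C | intermediate
15 | 3-[2,4-bis(allyloxy)phenyl]-5,7-dimethoxy-6-prenyl-2H-chromene | COc1cc2OCC(c3ccc(OCC=C)cc3OCC=C)=Cc2c(OC)c1CC=C(C)C | intermediate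
16 | dehydroglyasperin D, 4-[5,7-dimethoxy-6-(3-methylbut-2-en-1-yl)-2H-chromen-3-yl]benzene-1,3-diol | COc1cc2c(c(OC)c1CC=C(C)C)C=C(c1ccc(O)cc1O)CO2 | target

**Totals and risks**
Total step count: 8. Longest linear sequence: 7 (steps 1, 2, 3, 5, 6, 7, 8).

Step 6 is the most likely to fail: the iodine(III) reagent may attack the prenyl alkene or an electron-rich arene, or substitute at C3 instead of triggering aryl migration. The fallback avoids electrophilic oxidants and sets out from flavanone 11. NaH and MOMCl in THF/DMF open the ring by E1cB and trap the phenoxide as the 2'-O-MOM chalcone F1. Nucleophilic Weitz–Scheffer epoxidation (H2O2, NaOH, MeOH/THF), which leaves the prenyl and allyl alkenes alone, gives the trans-epoxide F2. BF3·OEt2 in CH2Cl2 at −20 °C opens the benzylic epoxide with 1,2-acyl shift to the α-formyl deoxybenzoin F3. HCl in MeOH then removes the MOM group and cyclodehydrates the resulting hemiacetal, and the route is rejoined at isoflavone 13.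

Step 3 is second: the Lewis acid may add across or cyclise the prenyl group before C-acetylation is complete. The fallback is photochemical and sets out from phenol 5. Ac2O and pyridine give the aryl acetate F4, and photo-Fries rearrangement (254 nm, degassed MeOH) moves the acetyl group to the only free positions, both ortho and equivalent, to rejoin at acetophenone 7.

Step 7 is third: the hindered, electron-rich 4-ketone may reduce incompletely, or the stabilised C4 cation may be captured by the 2'-ether oxygen during dehydration. The fallback avoids a C4 cation and sets out from isoflavone 13. L-Selectride in THF at −78 °C gives the isoflavanone F5 by conjugate reduction. KHMDS and PhNTf2 at −78 °C give the enol triflate F6. Pd(OAc)2/PPh3 with HCO2H/Bu3N in DMF at 60 °C then reduces the C–OTf bond and removes both allyl groups in the same operation, rejoining at target 16.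

**Further compounds**
F1 | step 6 | (E)-3-[2,4-bis(allyloxy)phenyl]-1-[2,4-dimethoxy-6-(methoxymethoxy)-3-prenylphenyl]prop-2-en-1-one | COCOc1cc(OC)c(CC=C(C)C)c(OC)c1C(=O)/C=C/c1ccc(OCC=C)cc1OCC=C
F2 | step 6 | trans-{3-[2,4-bis(allyloxy)phenyl]oxiran-2-yl}[2,4-dimethoxy-6-(methoxymethoxy)-3-prenylphenyl]methanone (racemic, one enantiomer drawn) | COCOc1cc(OC)c(CC=C(C)C)c(OC)c1C(=O)[C@H]1O[C@@H]1c1ccc(OCC=C)cc1OCC=C
F3 | step 6 | 2-[2,4-bis(allyloxy)phenyl]-3-[2,4-dimethoxy-6-(methoxymethoxy)-3-prenylphenyl]-3-oxopropanal (racemic, enolisable) | COCOc1cc(OC)c(CC=C(C)C)c(OC)c1C(=O)C(C=O)c1ccc(OCC=C)cc1OCC=C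
F4 | step 3 | 3,5-dimethoxy-4-(3-methylbut-2-en-1-yl)phenyl acetate | CC(=O)Oc1cc(OC)c(CC=C(C)C)c(OC)c1
F5 | step 7 | (±)-3-[2,4-bis(allyloxy)phenyl]-5,7-dimethoxy-6-prenylchroman-4-one | COc1cc2OCC(c3ccc(OCC=C)cc3OCC=C)C(=O)c2c(OC)c1CC=C(C)C
F6 | step 7 | 3-[2,4-bis(allyloxy)phenyl]-5,7-dimethoxy-6-prenyl-2H-chromen-4-yl trifluoromethanesulfonate | COc1cc2OCC(c3ccc(OCC=C)cc3OCC=C)=C(OS(=O)(=O)C(F)(F)F)c2c(OC)c1CC=C(C)C
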